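**Plan**
- Retrosynthetic cuts: first the C6–allyl bond together with the C6–C7 hydrogens (reductive allylation of a dienone), then the C3a=C4 unsaturation, then the O3–C3a bond and both C2–O bonds of the dioxolane (back to a p-quinol plus formaldehyde), then the quinol oxygen (phenol dearomatization), and last the C1′=C2′ alkene of a stilbene precursor (Grignard addition and dehydration).
- Enabling feature: in the dioxolane ring (O1–C2–O3–C3a–C7a) O1 sits on the quaternary carbon C7a and O3 on C3a, which is β to the C5 ketone. At the dienone level C7a is the carbinol carbon of a 4-alkyl-4-hydroxycyclohexa-2,5-dienone with two diastereotopic enone arms. A formaldehyde hemiacetal on that OH can therefore close the five-membered ring by oxa-Michael addition and make C7a stereogenic in the same event.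
- Forward order: the two benzene rings are joined through the C1′–C2′ chain, the phenol ring becomes the carbocycle by dearomatization, the dioxolane is the last ring to close, and oxidation-level adjustment and allylation follow.
- Stereochemistry: the side-chain centre C2′ comes from Ir-catalysed asymmetric hydrogenation. C7a comes from catalyst-controlled choice of the enone arm (the cis-fused C3a centre is transient). C6 comes from alkylation anti to the pseudo-axial C7a side chain, which should also be the more stable epimer.

Key step: step 6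

Numbering used: 1,3-benzodioxole numbering for the bicycle (O1, C2, O3, C3a, C4, C5, C6, C7, C7a); C1′/C2′ for the ArCH2 and CHMe carbons of the side chain.

Assumption: the sense of induction of the Ir–PHOX catalyst (step 3) and of the chiral phosphoric acid (step 6) is taken by analogy with the parent substrate classes. If a trial shows the opposite sense, the mirror-image catalyst is used and nothing else changes.

**Step 1**
Reactants: 1 5-(chloromethyl)-1,2,3-trimethoxybenzene (3,4,5-trimethoxybenzyl chloride); 2 1-[4-(benzyloxy)phenyl]ethan-1-one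
Product: 4 rac-2-[4-(benzyloxy)phenyl]-1-(3,4,5-trimethoxyphenyl)propan-2-ol, via Grignard reagent 3 (not isolated)
Conditions: Mg turnings, cat. I2, THF, 0 °C, slow addition of 1; then 2, 0 °C to rt; aq. NH4Cl
Reagents that add atoms: none
Why: Grignard addition of a benzylic organomagnesium to an aryl methyl ketone; slow addition at low temperature should keep Wurtz homocoupling down, and the carbinol centre is removed in step 2, so it needs no control.

**Step 2**
Reactants: 4 rac-2-[4-(benzyloxy)phenyl]-1-(3,4,5-trimethoxyphenyl)propan-2-ol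
Product: 5 5-[(1E)-2-[4-(benzyloxy)phenyl]prop-1-en-1-yl]-1,2,3-trimethoxybenzene
Conditions: TsOH·H2O (5 mol %), toluene, reflux with azeotropic removal of water; recrystallization
Reagents that add atoms: none
Why: Acid-catalysed E1 dehydration of a tertiary benzylic alcohol; under these equilibrating conditions the conjugated trisubstituted (E)-stilbene (aryl groups trans) should dominate, and crystallization should remove the (Z)- and 1,1-disubstituted isomers.

**Step 3**
Reactants: 5 5-[(1E)-2-[4-(benzyloxy)phenyl]prop-1-en-1-yl]-1,2,3-trimethoxybenzene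
Product: 6 5-[(2R)-2-[4-(benzyloxy)phenyl]propyl]-1,2,3-trimethoxybenzene
Conditions: [Ir(cod)((S)-tBu-PHOX)]BArF (1 mol %), H2 (50 bar), CH2Cl2, rt
Reagents that add atoms: none
Why: Iridium–P,N-catalysed asymmetric hydrogenation of an unfunctionalized (E)-1,2-diarylpropene, the standard substrate class for these catalysts; face selection by the chiral ligand sets C2′ as (R), and the benzyl and methyl ethers are inert.

**Step 4**
Reactants: 6 5-[(2R)-2-[4-(benzyloxy)phenyl]propyl]-1,2,3-trimethoxybenzene
Product: 7 4-[(2R)-1-(3,4,5-trimethoxyphenyl)propan-2-yl]phenol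
Conditions: H2 (1 atm), 10 % Pd/C, EtOAc–EtOH, rt
Reagents that add atoms: none
Why: Hydrogenolysis of a benzyl aryl ether; the C2′ centre carries no heteroatom and should not be touched.

**Step 5**
Reactants: 7 4-[(2R)-1-(3,4,5-trimethoxyphenyl)propan-2-yl]phenol
Product: 9 4-hydroxy-4-[(2R)-1-(3,4,5-trimethoxyphenyl)propan-2-yl]cyclohexa-2,5-dien-1-one, via p-peroxyquinol 8 (not isolated)
Conditions: Oxone, NaHCO3, MeCN–H2O, rt; then aq. Na2S2O3
Reagents that add atoms: Oxone (active component potassium peroxymonosulfate), [K+].[O-]S(=O)(=O)OO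
Why: Oxidative dearomatization of a p-alkylphenol by singlet oxygen generated from buffered peroxymonosulfate gives the 4-hydroperoxydienone, which thiosulfate reduces to the p-quinol; no phenoxonium cation is formed, so the trimethoxyphenyl ring should not trap at C4, and C4 of 9 is not yet stereogenic because the two enone arms are constitutionally identical.

**Step 6**
Reactants: 9 4-hydroxy-4-[(2R)-1-(3,4,5-trimethoxyphenyl)propan-2-yl]cyclohexa-2,5-dien-1-one
Product: 11 (3aR,7aS)-7a-[(2R)-1-(3,4,5-trimethoxyphenyl)propan-2-yl]-3a,4-dihydro-1,3-benzodioxol-5(7aH)-one, via hemiacetal 10 (not isolated)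
Conditions: paraformaldehyde (5 equiv), (R)-TRIP (3,3′-bis(2,4,6-triisopropylphenyl)-BINOL hydrogen phosphate, 10 mol %), 1,2-dichloroethane, 40 °C
Reagents that add atoms: formaldehyde (from paraformaldehyde), C=O
Why: The acid releases formaldehyde, which adds reversibly to the tertiary OH of 9 to give hemiacetal 10; the phosphoric acid then activates one enone carbonyl by hydrogen bonding while its phosphoryl oxygen holds the hemiacetal OH, and that oxygen adds to the β-carbon. The closest known reaction type is the Brønsted-acid-catalysed acetalization/oxa-Michael desymmetrization of p-quinols and p-peroxyquinols with aldehydes. The dioxolane closes in the 5-exo-trig mode, which can only give the cis ring fusion, so C3a follows from C7a. C7a becomes stereogenic through the choice between the two diastereotopic enone arms, and this choice is made by the chiral acid; because hemiacetal formation is reversible and both arms are reached from the same hemiacetal, all the material can pass through the favoured transition state. The step needs arm selectivity (catalyst, tested with both antipodes against the bias of C2′), O- rather than C-attack on the enone (the trimethoxyphenyl ring could add in a Friedel–Crafts sense, but a weak acid should not trigger this), and a single closure (after ring formation the remaining arm has no hemiacetal partner).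

**Step 7**
Reactants: 11 (3aR,7aS)-7a-[(2R)-1-(3,4,5-trimethoxyphenyl)propan-2-yl]-3a,4-dihydro-1,3-benzodioxol-5(7aH)-one
Product: 13 (7aS)-7a-[(2R)-1-(3,4,5-trimethoxyphenyl)propan-2-yl]-1,3-benzodioxol-5(7aH)-one, via silyl dienol ether 12 (not isolated)
Conditions: LDA, TMSCl (in situ quench), THF, –78 °C; solvent exchange; Pd(OAc)2 (1.1 equiv), MeCN, rt
Reagents that add atoms: none
Why: Saegusa–Ito oxidation; C4 is the only enolizable position of 11, TMSCl present during deprotonation should trap the enolate before the acetal oxygen can leave by β-elimination, and the Pd(II) enolate should lose H-3a by syn β-hydride elimination to give the vinylogous ester, which removes the C3a centre and leaves C7a untouched.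

**Step 8**
Reactants: 13 (7aS)-7a-[(2R)-1-(3,4,5-trimethoxyphenyl)propan-2-yl]-1,3-benzodioxol-5(7aH)-one
Product: 15 (6R,7aR)-6-allyl-7a-[(2R)-1-(3,4,5-trimethoxyphenyl)propan-2-yl]-7,7a-dihydro-1,3-benzodioxol-5(6H)-one, via lithium dienolate 14 (not isolated)
Conditions: L-Selectride (1.05 equiv), THF, –78 °C; then allyl bromide (3 equiv), DMPU, –78 to 0 °C
Reagents that add atoms: allyl bromide, C=CCBr
Why: Reductive alkylation of an enone: the bulky borohydride should deliver hydride 1,4 only to the unsubstituted C6=C7 arm (the C3a=C4 arm is a β-alkoxy enone, deactivated and β-substituted), and the regiodefined C5–C6 enolate is allylated at C6; the dioxolane holds O1 near the plane of the C3a=C4 bond, so the C7a side chain is pseudo-axial and allyl bromide should approach C6 from the opposite face, giving the 6,7a-trans (6R) product, which should also be the more stable epimer (allyl pseudo-equatorial).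

**Compound list**
1 | 5-(chloromethyl)-1,2,3-trimethoxybenzene | COc1cc(CCl)cc(OC)c1OC | starting material
2 | 1-[4-(benzyloxy)phenyl]ethan-1-one | CC(=O)c1ccc(OCc2ccccc2)cc1 | starting material
3 | (3,4,5-trimethoxybenzyl)magnesium chloride | COc1cc(C[Mg]Cl)cc(OC)c1OC | intermediate
4 | rac-2-[4-(benzyloxy)phenyl]-1-(3,4,5-trimethoxyphenyl)propan-2-ol | CC(O)(Cc1cc(OC)c(OC)c(OC)c1)c1ccc(OCc2ccccc2)cc1 | intermediate
5 | 5-[(1E)-2-[4-(benzyloxy)phenyl]prop-1-en-1-yl]-1,2,3-trimethoxybenzene | C/C(=C\c1cc(OC)c(OC)c(OC)c1)c1ccc(OCc2ccccc2)cc1 | intermediate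
6 | 5-[(2R)-2-[4-(benzyloxy)phenyl]propyl]-1,2,3-trimethoxybenzene | C[C@H](Cc1cc(OC)c(OC)c(OC)c1)c1ccc(OCc2ccccc2)cc1 | intermediate
7 | 4-[(2R)-1-(3,4,5-trimethoxyphenyl)propan-2-yl]phenol | C[C@H](Cc1cc(OC)c(OC)c(OC)c1)c1ccc(O)cc1 | intermediate
8 | 4-hydroperoxy-4-[(2R)-1-(3,4,5-trimethoxyphenyl)propan-2-yl]cyclohexa-2,5-dien-1-one | O=C1C=CC(OO)([C@H](C)Cc2cc(OC)c(OC)c(OC)c2)C=C1 | intermediate
9 | 4-hydroxy-4-[(2R)-1-(3,4,5-trimethoxyphenyl)propan-2-yl]cyclohexa-2,5-dien-1-one | O=C1C=CC(O)([C@H](C)Cc2cc(OC)c(OC)c(OC)c2)C=C1 | intermediate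
10 | 4-(hydroxymethoxy)-4-[(2R)-1-(3,4,5-trimethoxyphenyl)propan-2-yl]cyclohexa-2,5-dien-1-one | O=C1C=CC(OCO)([C@H](C)Cc2cc(OC)c(OC)c(OC)c2)C=C1 | intermediate
11 | (3aR,7aS)-7a-[(2R)-1-(3,4,5-trimethoxyphenyl)propan-2-yl]-3a,4-dihydro-1,3-benzodioxol-5(7aH)-one | O=C1C=C[C@]2([C@H](C)Cc3cc(OC)c(OC)c(OC)c3)OCO[C@@H]2C1 | intermediate
12 | (3aR,7aS)-7a-[(2R)-1-(3,4,5-trimethoxyphenyl)propan-2-yl]-5-(trimethylsilyloxy)-3a,7a-dihydro-1,3-benzodioxole | C[Si](C)(C)OC1=C[C@H]2OCO[C@@]2([C@H](C)Cc3cc(OC)c(OC)c(OC)c3)C=C1 | intermediate
13 | (7aS)-7a-[(2R)-1-(3,4,5-trimethoxyphenyl)propan-2-yl]-1,3-benzodioxol-5(7aH)-one | O=C1C=C[C@]2([C@H](C)Cc3cc(OC)c(OC)c(OC)c3)OCOC2=C1 | intermediate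
14 | lithium (7aR)-7a-[(2R)-1-(3,4,5-trimethoxyphenyl)propan-2-yl]-7,7a-dihydro-1,3-benzodioxol-5-olate | [Li+].[O-]C1=CC[C@]2([C@H](C)Cc3cc(OC)c(OC)c(OC)c3)OCOC2=C1 | intermediate
15 | (6R,7aR)-6-allyl-7a-[(2R)-1-(3,4,5-trimethoxyphenyl)propan-2-yl]-7,7a-dihydro-1,3-benzodioxol-5(6H)-one | C=CC[C@@H]1C[C@]2([C@H](C)Cc3cc(OC)c(OC)c(OC)c3)OCOC2=CC1=O | target

**Step count**
Total: 8 steps. Longest linear sequence: 8 steps (from 1 and 2 to 15).

**Steps most likely to fail**

Step 6. The discrimination between the two diastereotopic enone arms may be poor if the preference of the catalyst and the bias of the C2′ centre oppose each other. Turnover may also be slow with formaldehyde oligomers, and the acid may trigger attack of the trimethoxyphenyl ring on the enone. The fallback sets out from 9 and moves the arm selection to a different nucleophile and catalyst type. Phenylboronic acid and a bifunctional cinchona-derived amine–thiourea in toluene should form the boronic acid hemiester of the quinol OH, which adds intramolecularly to one enone arm (the known hemiester oxa-Michael reaction of γ-hydroxy enones) to give the cyclic phenylboronate (3aR,7aS)-2-phenyl-7a-[(2R)-1-(3,4,5-trimethoxyphenyl)propan-2-yl]-3a,4-dihydro-1,3,2-benzodioxaborol-5(7aH)-one F1. Transesterification with pinacol should free the cis-diol (4S,5R)-4,5-dihydroxy-4-[(2R)-1-(3,4,5-trimethoxyphenyl)propan-2-yl]cyclohex-2-en-1-one F2. Mild methylene-acetal formation (dimethoxymethane, LiBr, cat. TsOH, rt) then brings the material back to the route at 11.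

Step 7. The lithium enolate may expel the acetal oxygen by β-elimination (the reverse of the oxa-Michael step) before it is silylated, which would open the dioxolane or scramble C7a. The fallback sets out from 11 and avoids any metal enolate. Selenenylation through the neutral enol (PhSeCl, EtOAc, rt) should give the α-selanyl ketone (3aS,7aS)-4-(phenylselanyl)-7a-[(2R)-1-(3,4,5-trimethoxyphenyl)propan-2-yl]-3a,4-dihydro-1,3-benzodioxol-5(7aH)-one F3, as a mixture at C4 that can equilibrate. Oxidation to the selenoxide (NaIO4, aq. THF, 0 °C to rt) and syn-elimination towards H-3a returns to the route at 13.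

Step 8. The hydride may attack the carbonyl 1,2 instead of 1,4, the electrophile may enter on the wrong face of the enolate, and O-allylation or double alkylation may compete. The fallback sets out from 13 and separates reduction from alkylation. Hydrogenation with RhCl(PPh3)3 (H2, 1 atm, benzene–EtOH), which takes the disubstituted alkene of a cross-conjugated dienone and leaves the trisubstituted one, should give (7aR)-7a-[(2R)-1-(3,4,5-trimethoxyphenyl)propan-2-yl]-7,7a-dihydro-1,3-benzodioxol-5(6H)-one F4. Kinetic α′-deprotonation of this vinylogous ester (LDA, THF, –78 °C; Stork–Danheiser alkylation) and allyl bromide, followed if necessary by base equilibration at C6 (DBU, CH2Cl2) to the trans epimer, returns to the route at 15.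

**Further compounds**
F1 | step 6 | (3aR,7aS)-2-phenyl-7a-[(2R)-1-(3,4,5-trimethoxyphenyl)propan-2-yl]-3a,4-dihydro-1,3,2-benzodioxaborol-5(7aH)-one | O=C1C=C[C@]2([C@H](C)Cc3cc(OC)c(OC)c(OC)c3)OB(c3ccccc3)O[C@@H]2C1
F2 | step 6 | (4S,5R)-4,5-dihydroxy-4-[(2R)-1-(3,4,5-trimethoxyphenyl)propan-2-yl]cyclohex-2-en-1-one | O=C1C=C[C@@](O)([C@H](C)Cc2cc(OC)c(OC)c(OC)c2)[C@H](O)C1
F3 | step 7 | (3aS,7aS)-4-(phenylselanyl)-7a-[(2R)-1-(3,4,5-trimethoxyphenyl)propan-2-yl]-3a,4-dihydro-1,3-benzodioxol-5(7aH)-one (mixture at C4) | O=C1C=C[C@]2([C@H](C)Cc3cc(OC)c(OC)c(OC)c3)OCO[C@@H]2C1[Se]c1ccccc1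
F4 | step 8 | (7aR)-7a-[(2R)-1-(3,4,5-trimethoxyphenyl)propan-2-yl]-7,7a-dihydro-1,3-benzodioxol-5(6H)-one | O=C1CC[C@]2([C@H](C)Cc3cc(OC)c(OC)c(OC)c3)OCOC2=C1
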